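Numbering: atoms C1–C27 follow the order of the target SMILES. Ring A = C3–C6, C8; ring B = C2, C3, C8–C11, C13, C27; ring C = C13–C15, C25–C27; ring D = C15, C19–C21, C25. β is the face of the C15 carboxyl and α the face of C25–H.
Cuts, in retrosynthetic order: ester O–CH3; C9–C10 (as a C9=C10 metathesis alkene); C27–C2 (alkenyl-metal plus ketone); C13–C11 (Claisen); C21–C25 (1,2-shift, back to a decalin with a C22–C25 bond); the two C22–CH3 bonds; the Robinson bonds C15–C19 and C22–C25; in ring A, C3–C8.
Enabling feature: ring D carries the isopropyl carbon C22 on C21, next to the ring-fusion methine C25 and 1,3 to the quaternary, carboxyl-bearing C15. This is what remains when the 3-hydroxy-4,4-dimethylcyclohexane ring (C15, C19–C22, C25) of a trans-decalin shrinks by moving C25 from C22 to C21.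
Forward order: ring C is bought, the six-membered forerunner of ring D is annulated and contracted to ring D, and C13 is crotylated. Ring A is built separately from citronellene by enyne cyclisation, the halves are joined at C27–C2, and ring B is closed last.
Stereochemistry: C15 comes from a valine-amide auxiliary; C25, C21 and C27 from substrate control (angular ester, equatorial attack); C13 and C11 from a chair Claisen on the α face; C6 from (R)-citronellene; C8 and the C2=C3 geometry from the zirconacycle.

Key step: step 9

Assumption: the L-valine diethylamide/Cu(OAc)2 protocol is taken to deliver the (R)-configured adduct 6; if the sense were opposite, the D-auxiliary would be used with nothing else changed.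

Step 1
Reactants: 1 methyl 2-oxocyclohexane-1-carboxylate; 2 L-valine diethylamide
Product: 3 methyl 2-{[(2S)-1-(diethylamino)-3-methyl-1-oxobutan-2-yl]amino}cyclohex-1-ene-1-carboxylate
Conditions: conc. HCl (cat.), 4 Å MS, toluene, 60 °C
Reagents that add atoms: L-valine diethylamide (2), N[C@@H](C(C)C)C(=O)N(CC)CC
Why: Acid-catalysed condensation of a β-keto ester with a primary amine gives the hydrogen-bonded enamino ester, the usual substrate for auxiliary-controlled Michael additions, and no stereocentre is formed.

Step 2
Reactants: 3 enamino ester; 4 but-3-en-2-one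
Product: 6 methyl (1R)-2-oxo-1-(3-oxobutyl)cyclohexane-1-carboxylate, via imine adduct 5 (not isolated)
Conditions: Cu(OAc)2·H2O (5 mol %), acetone, 23 °C; then 2 M HCl, 0 °C
Reagents that add atoms: but-3-en-2-one (4), CC(=O)C=C; water, O
Why: In this copper(II)-catalysed Michael addition of a chiral enamino ester, the chelate formed by enamine N, ester O and amide O leaves one face of C15 open, which should set the quaternary centre as R, and the acidic work-up hydrolyses imine 5 and returns the auxiliary.

Step 3
Reactants: 6 diketo ester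
Product: 7 methyl (4aR)-2-oxo-3,4,5,6,7,8-hexahydronaphthalene-4a(2H)-carboxylate
Conditions: pyrrolidine (cat.), AcOH (cat.), toluene, reflux, Dean–Stark
Reagents that add atoms: none
Why: The intramolecular aldol condensation that completes the Robinson annulation closes the six-membered forerunner of ring D (C22–C25) under amine/acid catalysis, which is too mild for retro-Michael loss of the C15 configuration.

Step 4
Reactants: 7 octalone ester; 8 iodomethane
Product: 9 methyl (4aR)-1,1-dimethyl-2-oxo-1,3,4,5,6,7-hexahydronaphthalene-4a(2H)-carboxylate (alkene C25=C26)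
Conditions: KOt-Bu (2.5 equiv), t-BuOH–THF, 23 °C; MeI, 0 → 23 °C
Reagents that add atoms: iodomethane (8), CI
Why: Deconjugative α,α-dialkylation of the extended dienolate, as in the classical 4,4-dimethylation of Δ4-3-keto steroids, places both methyl groups on C22 and moves the alkene to C25=C26.

Step 5
Reactants: 9 β,γ-unsaturated ketone
Product: 10 methyl (4aR)-1,1-dimethyl-2,7-dioxo-1,3,4,5,6,7-hexahydronaphthalene-4a(2H)-carboxylate
Conditions: Rh2(cap)4 (1 mol %), t-BuOOH (70 % aq.), 1,2-dichloroethane, 40 °C
Reagents that add atoms: tert-butyl hydroperoxide, CC(C)(C)OO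
Why: Dirhodium-catalysed peroxide allylic oxidation, established for Δ5-steroids giving 7-ketones, can only attack C27 because the other allylic carbons C15 and C22 are quaternary.

Step 6
Reactants: 10 ene-dione
Product: 11 methyl (4aR,8aS)-1,1-dimethyl-2,7-dioxooctahydronaphthalene-4a(2H)-carboxylate (trans-decalin)
Conditions: H2 (50 bar), 10 % Pd/C, EtOAc, 40 °C
Reagents that add atoms: none
Why: Heterogeneous catalytic hydrogenation of the enone should add hydrogen to C25 from the α face, away from the angular ester and the β-methyl on C22, giving the trans fusion that is also the more stable one.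

Step 7
Reactants: 11 trans-decalin dione
Product: 12 methyl (4aS,8aS)-7,7-(ethane-1,2-diyldioxy)-1,1-dimethyl-2-oxooctahydronaphthalene-4a(2H)-carboxylate
Conditions: HOCH2CH2OH (1.1 equiv), PPTS (cat.), benzene, reflux, Dean–Stark
Reagents that add atoms: ethane-1,2-diol, OCCO
Why: This acid-catalysed ketalisation should be chemoselective because the C27 carbonyl has two CH2 neighbours whereas C21 is neopentyl beside C22, so one equivalent of diol should mask C27 only.

Step 8
Reactants: 12 keto ketal
Product: 13 methyl (2S,4aS,8aS)-7,7-(ethane-1,2-diyldioxy)-2-hydroxy-1,1-dimethyloctahydronaphthalene-4a(2H)-carboxylate (equatorial β-OH on C21)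
Conditions: NaBH4, MeOH, 0 °C
Reagents that add atoms: none
Why: Borohydride reduction of a 4,4-dimethyl-3-keto-type decalone proceeds by axial hydride delivery from the α face, because the axial β-methyl on C22 blocks the equatorial path, and so should give the equatorial (21S) alcohol as in 3β-hydroxy triterpenoids.

Step 9
Reactants: 13 equatorial alcohol
Product: 15 methyl (3aS,7aS)-6,6-(ethane-1,2-diyldioxy)-1-(propan-2-ylidene)octahydro-3aH-indene-3a-carboxylate, via equatorial triflate 14 (not isolated)
Conditions: Tf2O, 2,6-lutidine, CH2Cl2, −78 → 23 °C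
Reagents that add atoms: trifluoromethanesulfonic anhydride, O=S(=O)(OS(=O)(=O)C(F)(F)F)C(F)(F)F (its CF3SO2 group is found in 14 only)
Why: O-Triflation makes the equatorial C21 oxygen a nucleofuge that can leave neither by SN2 (neopentyl) nor by anti-E2 (no anti hydrogen), so ionisation is assisted by the antiperiplanar C22–C25 σ bond, C25 moves with retention from C22 to the rear of C21, and the tertiary C22 cation gives up the C21 hydrogen to the base to form the tetrasubstituted isopropylidene. The closest known reaction type is the Wagner–Meerwein A-ring contraction of 3β-hydroxy-4,4-dimethyl steroids and triterpenoids on activation of the hydroxyl. Ring D is closed by a suprafacial 1,2-alkyl shift (six-to-five ring contraction, new bond C21–C25) and not by an exo or endo cyclisation, and relief of the 1,3-diaxial contact between the β-methyl on C22 and the ester adds driving force. No stereocentre is created in 15, and C15 and C25 are carried over untouched, so the trans fusion of the decalin becomes the trans fusion of the hydrindane. The step needs ring-bond shift to win over methyl shift, hydride shift and the alternative C19 shift: in the locked chair both methyl groups and both C20 hydrogens are gauche to the C–O bond, and of the two anti ring bonds only C22–C25 leads to a tertiary cation. The hindered, non-nucleophilic base shields the ketal from acid and cannot demethylate the ester should its carbonyl reversibly cap the C22 cation, and any isopropenyl isomer already has the correct C21–H and converges in step 10.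

Step 10
Reactants: 15 isopropylidene hydrindane
Product: 16 methyl (1R,3aS,7aS)-6,6-(ethane-1,2-diyldioxy)-1-(propan-2-yl)octahydro-3aH-indene-3a-carboxylate
Conditions: H2 (50 bar), PtO2, EtOAc–AcOH, 23 °C
Reagents that add atoms: none
Why: In this heterogeneous hydrogenation over Adams catalyst the surface can reach only the α face of ring D, which bears C25–H, because the angular ester covers the β face, so hydrogen should enter C21 cis to C25–H and leave the isopropyl β (21R), cis to C26 and the ester.

Step 11
Reactants: 16 isopropyl ketal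
Product: 17 methyl (1R,3aS,7aS)-6-oxo-1-(propan-2-yl)octahydro-3aH-indene-3a-carboxylate
Conditions: 1 M HCl, THF, 23 °C
Reagents that add atoms: water, O
Why: Acid-catalysed ketal hydrolysis frees the C27 ketone, and both α-carbons (C13, C26) are CH2 groups, so no stereocentre can epimerise.

Step 12
Reactants: 17 hydrindanone; 18 (E)-but-2-en-1-ol
Product: 21 methyl (1R,3aS,5R,7aS)-5-[(2S)-but-3-en-2-yl]-6-oxo-1-(propan-2-yl)octahydro-3aH-indene-3a-carboxylate, via dicrotyl ketal 19 (not isolated), via crotyl enol ether 20 (not isolated)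
Conditions: 18 (3 equiv), p-TsOH (cat.), toluene, reflux, Dean–Stark, then slow distillation (110–120 °C)
Reagents that add atoms: (E)-but-2-en-1-ol (18), C/C=C/CO
Why: In this ketal Claisen [3,3] rearrangement the enol ether forms towards C13, away from the ring fusion and the isopropyl-shielded C26, the allyl unit is delivered to the α face of C13 opposite the 1,3-diaxial ester, and the chair transition state of the E-crotyl/ring enol ether pair gives the syn C13/C11 relation, which corresponds to 13R,11S with C11 equatorial.

Step 13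
Reactants: 22 (R)-β-citronellene
Product: 24 (4R)-4-methylhex-5-enal, via secondary ozonide 23 (not isolated)
Conditions: O3 (1.0 equiv, Sudan III end point), CH2Cl2, −78 °C; Me2S, −78 → 23 °C
Reagents that add atoms: ozone, [O-][O+]=O
Why: Ozonolysis is chemoselective here because electrophilic ozone consumes the electron-rich trisubstituted alkene well before the monosubstituted vinyl group, and the C6 stereocentre is not involved.

Step 14
Reactants: 24 aldehyde; 25 tetrabromomethane
Product: 26 (5R)-1,1-dibromo-5-methylhepta-1,6-diene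
Conditions: CBr4, PPh3, CH2Cl2, 0 °C
Reagents that add atoms: tetrabromomethane (25), BrC(Br)(Br)Br
Why: The first stage of the Corey–Fuchs sequence, a Wittig-type dibromo-olefination, adds carbon C2 under neutral conditions that leave the remote C6 centre alone.

Step 15
Reactants: 26 dibromodiene; 8 iodomethane
Product: 28 (3R)-3-methyloct-1-en-6-yne, via lithium acetylide 27 (not isolated)
Conditions: n-BuLi (2.1 equiv), THF, −78 → 0 °C; MeI, 0 → 23 °C
Reagents that add atoms: iodomethane (8), CI; n-butyllithium, [Li]CCCC (Li in 27 only)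
Why: The second stage of the Corey–Fuchs sequence (Br/Li exchange, 1,2-shift to the alkyne, deprotonation) gives the acetylide, which is methylated in the same flask to install C1.

Step 16
Reactants: 28 enyne
Product: 30 (1Z,2S,3R)-1-(1-iodoethylidene)-2-(iodomethyl)-3-methylcyclopentane, via zirconabicycle 29 (not isolated)
Conditions: Cp2ZrCl2, n-BuLi (2 equiv), THF, −78 → 23 °C; I2 (2.2 equiv), −78 → 23 °C
Reagents that add atoms: iodine, II; zirconocene dichloride, Cl[Zr+2]Cl.[cH-]1cccc1.[cH-]1cccc1 (Cp2Zr in 29 only)
Why: Negishi zirconocene-mediated enyne bicyclisation closes ring A (C3–C8) with the allylic C6 methyl pseudo-equatorial, so C9 should end up trans to it (8S), and because zirconium bridges C2 and C9 in one five-membered metallacycle, iodinolysis with retention places iodine on C2 cis to C8 (Z).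

Step 17
Reactants: 30 diiodide
Product: 31 {[(1S,2Z,5R)-2-(1-iodoethylidene)-5-methylcyclopentyl]methyl}triphenylphosphonium iodide
Conditions: PPh3, MeCN, reflux
Reagents that add atoms: triphenylphosphine, c1ccc(cc1)P(c1ccccc1)c1ccccc1
Why: SN2 quaternisation of the soft, non-basic phosphine occurs only at the primary C9 iodide, since the alkenyl iodide cannot undergo SN2 and elimination is not induced.

Step 18
Reactants: 31 phosphonium iodide
Product: 33 (1Z,2S,3R)-2-ethenyl-1-(1-iodoethylidene)-3-methylcyclopentane, via phosphorus ylide 32 (not isolated)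
Conditions: NaHMDS, THF, −78 → 0 °C; (CH2O)n, 0 → 23 °C
Reagents that add atoms: formaldehyde (from paraformaldehyde), C=O
Why: Wittig olefination of formaldehyde by the non-stabilised C9 ylide turns CH2I into a vinyl group, the amide base avoids iodine–metal exchange at C2, and the carbanion sits on C9, so C8 keeps its configuration.

Step 19
Reactants: 33 ring-A alkenyl iodide; 21 ketone
Product: 36 methyl (1R,3aS,5R,6R,7aS)-5-[(2S)-but-3-en-2-yl]-6-{(1Z)-1-[(2S,3R)-2-ethenyl-3-methylcyclopentylidene]ethyl}-6-hydroxy-1-(propan-2-yl)octahydro-3aH-indene-3a-carboxylate, via alkenyllithium 34 (not isolated), via alkenylcerium dichloride 35 (not isolated)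
Conditions: 33, t-BuLi (2 equiv), Et2O, −78 °C; CeCl3, THF, −78 °C; 21, −78 → −40 °C; H2O
Reagents that add atoms: tert-butyllithium, [Li]C(C)(C)C (Li in 34 only); cerium(III) chloride, Cl[Ce](Cl)Cl (CeCl2 in 35 only)
Why: Iodine–lithium exchange with retention of geometry, transmetallation to the weakly basic organocerium and 1,2-addition should follow the equatorial trajectory usual for bulky nucleophiles on 2-substituted cyclohexanones, trans to the C11 chain, giving the axial α-hydroxyl (27R), while the hindered angular ester stays untouched at low temperature.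

Step 20
Reactants: 36 triene alcohol
Product: 37 methyl 9,10-didehydrosesterfisherate (2Z,9Z; 6R,8R,11S,13R,15S,21R,25S,27R in target numbering)
Conditions: Hoveyda–Grubbs II (10 mol %), 1,4-benzoquinone (cat.), toluene (1 mM), 80 °C
Reagents that add atoms: none
Why: Ring-closing metathesis joins the two monosubstituted vinyl groups to close the eight-membered ring B, helped by the gauche diequatorial C13 and C27 bonds and by the Z alkene C2=C3 that holds C8 next to C27, while the tetrasubstituted alkene is inert and the ring size allows only a Z C9=C10.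

Step 21
Reactants: 37 cyclooctadiene
Product: 38 methyl sesterfisherate (6R,8S,11S,13R,15S,21R,25S,27R)
Conditions: 2-O2NC6H4SO2NHNH2, Et3N, CH2Cl2, 23 °C
Reagents that add atoms: none
Why: Diimide reduction transfers H2 in a concerted way to the strained cis-disubstituted C9=C10 alkene only, leaving the tetrasubstituted C2=C3 and avoiding the alkene migration or allylic hydrogenolysis that metal catalysts could cause.

Step 22
Reactants: 38 methyl ester
Product: 39 sesterfisheric acid
Conditions: NaSEt, DMF, 100 °C; 0.5 M HCl to pH 4, 0 °C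
Reagents that add atoms: none
Why: SN2 dealkylation of the methyl ester by thiolate attacks the unhindered O–CH3 carbon and not the shielded neopentyl carbonyl, and it avoids the strong acid that would ionise the tertiary allylic alcohol.

Compound list
1 | methyl 2-oxocyclohexane-1-carboxylate | COC(=O)C1CCCCC1=O | starting material
2 | L-valine diethylamide | N[C@@H](C(C)C)C(=O)N(CC)CC | starting material
3 | methyl 2-{[(2S)-1-(diethylamino)-3-methyl-1-oxobutan-2-yl]amino}cyclohex-1-ene-1-carboxylate | COC(=O)C1=C(N[C@@H](C(C)C)C(=O)N(CC)CC)CCCC1 | intermediate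
4 | but-3-en-2-one | CC(=O)C=C | starting material
5 | C25 imine of 6 with the auxiliary (formed in situ) | C1C[C@@](C(=O)OC)(CCC(C)=O)C(=N[C@@H](C(C)C)C(=O)N(CC)CC)CC1 | intermediate
6 | methyl (1R)-2-oxo-1-(3-oxobutyl)cyclohexane-1-carboxylate | C1C[C@@](C(=O)OC)(CCC(C)=O)C(=O)CC1 | intermediate
7 | methyl (4aR)-2-oxo-3,4,5,6,7,8-hexahydronaphthalene-4a(2H)-carboxylate | C1C[C@@]2(C(=O)OC)CCC(=O)C=C2CC1 | intermediate
8 | iodomethane | CI | starting material
9 | methyl (4aR)-1,1-dimethyl-2-oxo-1,3,4,5,6,7-hexahydronaphthalene-4a(2H)-carboxylate | C1C[C@@]2(C(=O)OC)CCC(=O)C(C)(C)C2=CC1 | intermediate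
10 | methyl (4aR)-1,1-dimethyl-2,7-dioxo-1,3,4,5,6,7-hexahydronaphthalene-4a(2H)-carboxylate | C1C[C@@]2(C(=O)OC)CCC(=O)C(C)(C)C2=CC1=O | intermediate
11 | methyl (4aR,8aS)-1,1-dimethyl-2,7-dioxooctahydronaphthalene-4a(2H)-carboxylate | C1C[C@@]2(C(=O)OC)CCC(=O)C(C)(C)[C@@H]2CC1=O | intermediate
12 | methyl (4aS,8aS)-7,7-(ethane-1,2-diyldioxy)-1,1-dimethyl-2-oxooctahydronaphthalene-4a(2H)-carboxylate | C1C[C@@]2(C(=O)OC)CCC(=O)C(C)(C)[C@@H]2CC13OCCO3 | intermediate
13 | methyl (2S,4aS,8aS)-7,7-(ethane-1,2-diyldioxy)-2-hydroxy-1,1-dimethyloctahydronaphthalene-4a(2H)-carboxylate | C1C[C@@]2(C(=O)OC)CC[C@H](O)C(C)(C)[C@@H]2CC13OCCO3 | intermediate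
14 | C21 trifluoromethanesulfonate of 13 (formed in situ) | C1C[C@@]2(C(=O)OC)CC[C@H](OS(=O)(=O)C(F)(F)F)C(C)(C)[C@@H]2CC13OCCO3 | intermediate
15 | methyl (3aS,7aS)-6,6-(ethane-1,2-diyldioxy)-1-(propan-2-ylidene)octahydro-3aH-indene-3a-carboxylate | C1C[C@@]2(C(=O)OC)CCC(=C(C)C)[C@@H]2CC13OCCO3 | intermediate
16 | methyl (1R,3aS,7aS)-6,6-(ethane-1,2-diyldioxy)-1-(propan-2-yl)octahydro-3aH-indene-3a-carboxylate | C1C[C@@]2(C(=O)OC)CC[C@H](C(C)C)[C@@H]2CC13OCCO3 | intermediate
17 | methyl (1R,3aS,7aS)-6-oxo-1-(propan-2-yl)octahydro-3aH-indene-3a-carboxylate | C1C[C@@]2(C(=O)OC)CC[C@H](C(C)C)[C@@H]2CC1=O | intermediate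
18 | (E)-but-2-en-1-ol | C/C=C/CO | starting material
19 | C27 bis[(E)-but-2-enyl] ketal of 17 (formed in situ) | C1C[C@@]2(C(=O)OC)CC[C@H](C(C)C)[C@@H]2CC1(OC/C=C/C)OC/C=C/C | intermediate
20 | (E)-but-2-enyl C13=C27 enol ether of 17 (formed in situ) | C=1C[C@@]2(C(=O)OC)CC[C@H](C(C)C)[C@@H]2CC=1OC/C=C/C | intermediate
21 | methyl (1R,3aS,5R,7aS)-5-[(2S)-but-3-en-2-yl]-6-oxo-1-(propan-2-yl)octahydro-3aH-indene-3a-carboxylate | C=C[C@H](C)[C@H]1C[C@@]2(C(=O)OC)CC[C@H](C(C)C)[C@@H]2CC1=O | intermediate
22 | (R)-β-citronellene, (3R)-3,7-dimethylocta-1,6-diene | CC(C)=CCC[C@@H](C)C=C | starting material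
23 | secondary ozonide of the trisubstituted alkene of 22 (formed in situ) | CC1(C)OOC(CC[C@@H](C)C=C)O1 | intermediate
24 | (4R)-4-methylhex-5-enal | O=CCC[C@@H](C)C=C | intermediate
25 | tetrabromomethane | BrC(Br)(Br)Br | starting material
26 | (5R)-1,1-dibromo-5-methylhepta-1,6-diene | BrC(Br)=CCC[C@@H](C)C=C | intermediate
27 | [(5R)-5-methylhept-6-en-1-yn-1-yl]lithium (formed in situ) | [Li]C#CCC[C@@H](C)C=C | intermediate
28 | (3R)-3-methyloct-1-en-6-yne | CC#CCC[C@@H](C)C=C | intermediate
29 | zirconabicycle, Cp2Zr bridging C2 and C9 (formed in situ) | CC1=C2CC[C@@H](C)[C@@H]2C[Zr+2]1.[cH-]1cccc1.[cH-]1cccc1 | intermediate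
30 | (1Z,2S,3R)-1-(1-iodoethylidene)-2-(iodomethyl)-3-methylcyclopentane | C/C(I)=C1\CC[C@@H](C)[C@@H]1CI | intermediate
31 | {[(1S,2Z,5R)-2-(1-iodoethylidene)-5-methylcyclopentyl]methyl}triphenylphosphonium iodide | C/C(I)=C1\CC[C@@H](C)[C@@H]1C[P+](c1ccccc1)(c1ccccc1)c1ccccc1.[I-] | intermediate
32 | C9 triphenylphosphonium ylide of 31 (formed in situ) | C/C(I)=C1\CC[C@@H](C)[C@@H]1C=P(c1ccccc1)(c1ccccc1)c1ccccc1 | intermediate
33 | (1Z,2S,3R)-2-ethenyl-1-(1-iodoethylidene)-3-methylcyclopentane | C/C(I)=C1\CC[C@@H](C)[C@@H]1C=C | intermediate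
34 | C2 alkenyllithium from 33 (formed in situ) | C/C([Li])=C1\CC[C@@H](C)[C@@H]1C=C | intermediate
35 | C2 alkenylcerium dichloride from 34 (formed in situ) | C/C([Ce](Cl)Cl)=C1\CC[C@@H](C)[C@@H]1C=C | intermediate
36 | triene alcohol, C27–C2 adduct of 21 and 33 (2Z; 6R,8S,11S,13R,15S,21R,25S,27R) | C=C[C@H](C)[C@H]1C[C@@]2(C(=O)OC)CC[C@H](C(C)C)[C@@H]2C[C@]1(O)/C(C)=C3/CC[C@@H](C)[C@@H]3C=C | intermediate
37 | methyl 9,10-didehydrosesterfisherate (2Z,9Z) | C/C1=C2\CC[C@@H](C)[C@@H]2/C=C\[C@H](C)[C@H]2C[C@@]3(C(=O)OC)CC[C@H](C(C)C)[C@@H]3C[C@]12O | intermediate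
38 | methyl sesterfisherate | C/C1=C2\CC[C@@H](C)[C@@H]2CC[C@H](C)[C@H]2C[C@@]3(C(=O)OC)CC[C@H](C(C)C)[C@@H]3C[C@]12O | intermediate
39 | sesterfisheric acid | C/C1=C2\CC[C@@H](C)[C@@H]2CC[C@H](C)[C@H]2C[C@@]3(C(=O)O)CC[C@H](C(C)C)[C@@H]3C[C@]12O | target

Total steps: 22. Longest linear sequence: 16 steps (1–12 and 19–22). The ring-A branch has 6 steps (13–18).

Steps most likely to fail

Step 12. Several processes could erode the C11 configuration or the regiochemistry. These are enol-ether formation towards C26, a boat-type transition state, delivery to the β face, acid-induced transposition of the crotyl alcohol, and a second allylation.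
The fallback replaces the substrate-controlled sigmatropic step by a catalyst-controlled palladium allylic alkylation. It sets out from 17 and returns at 37.
- Racemic (E)-pent-3-en-2-yl methyl carbonate F1 is made from commercial (E)-pent-3-en-2-ol and methyl chloroformate.
- Ketone 17 is deprotonated kinetically (LDA, LiCl, THF, −78 °C) to the lithium C13=C27 enolate F2.
- F2 is allylated with F1 under Pd2(dba)3 and the BINAP antipode matched to 11S. The symmetrical 1,3-dimethylallyl–palladium unit removes the branched/linear question, and the ligand decides which terminus is attacked, giving the propenyl ketone F3.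
- Addition of 35 under the conditions of step 19 gives the adduct F4.
- Metathesis of F4 under the conditions of step 20 closes the same ring and delivers 37.

Step 19. The tetrasubstituted alkenyl-metal may enolise the α-branched ketone, or it may fail to add because of steric compression at the incipient C27–C2 bond.
The fallback joins the halves at C9=C10 first and forms C27–C2 intramolecularly. It sets out from 21 and 31, returns at 37, and bypasses steps 18–20.
- Ozonolysis of the vinyl group of 21 (O3; Me2S) gives the keto aldehyde F5.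
- F5 is condensed chemoselectively at −78 °C with ylide 32 (from 31 and NaHMDS) to the (Z)-alkenyl keto iodide F6.
- Iodine–lithium exchange (t-BuLi, THF–Et2O–pentane, −100 °C) gives the tethered alkenyllithium F7.
- In F7 the Z alkene and the equatorial C13 chain hold C2 close to the carbonyl, so that closure to 37 should outrun proton transfer.

Step 10. Uptake of hydrogen at the tetrasubstituted alkene may be slow, the alkene may migrate on the catalyst, or the facial bias may be insufficient.
The fallback takes the C21 configuration from the stereospecific shift and not from the hydrogenation. It sets out from 13 and returns at 16.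
- Triflate 14 is generated in the presence of 2,6-di-tert-butyl-4-methylpyridine. This base can reach only the methyl hydrogens of the C22 cation, so the isopropenyl hydrindane F8 should form.
- In F8 the α C21–H was never removed, and inversion at C21 has placed C22 on the β face.
- Hydrogenation of its unhindered 1,1-disubstituted alkene (Pd/C, H2 1 atm, EtOAc) then gives 16.

Further compounds
F1 | step 12 | rac-(E)-pent-3-en-2-yl methyl carbonate | C/C=C/C(C)OC(=O)OC
F2 | step 12 | lithium C13=C27 enolate of 17 | C=1C[C@@]2(C(=O)OC)CC[C@H](C(C)C)[C@@H]2CC=1O[Li]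
F3 | step 12 | methyl (1R,3aS,5R,7aS)-6-oxo-5-[(2S,3E)-pent-3-en-2-yl]-1-(propan-2-yl)octahydro-3aH-indene-3a-carboxylate | C/C=C/[C@H](C)[C@H]1C[C@@]2(C(=O)OC)CC[C@H](C(C)C)[C@@H]2CC1=O
F4 | step 12 | C27–C2 adduct of F3 and 35 (propenyl analogue of 36) | C/C=C/[C@H](C)[C@H]1C[C@@]2(C(=O)OC)CC[C@H](C(C)C)[C@@H]2C[C@]1(O)/C(C)=C3/CC[C@@H](C)[C@@H]3C=C
F5 | step 19 | methyl (1R,3aS,5R,7aS)-6-oxo-5-[(2R)-1-oxopropan-2-yl]-1-(propan-2-yl)octahydro-3aH-indene-3a-carboxylate | O=C[C@H](C)[C@H]1C[C@@]2(C(=O)OC)CC[C@H](C(C)C)[C@@H]2CC1=O
F6 | step 19 | (9Z)-alkenyl keto iodide, Wittig product of F5 and 32 | C/C(I)=C1\CC[C@@H](C)[C@@H]1/C=C\[C@H](C)[C@H]1C[C@@]2(C(=O)OC)CC[C@H](C(C)C)[C@@H]2CC1=O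
F7 | step 19 | C2 alkenyllithium from F6 | C/C([Li])=C1\CC[C@@H](C)[C@@H]1/C=C\[C@H](C)[C@H]1C[C@@]2(C(=O)OC)CC[C@H](C(C)C)[C@@H]2CC1=O
F8 | step 10 | methyl (1S,3aS,7aS)-6,6-(ethane-1,2-diyldioxy)-1-(prop-1-en-2-yl)octahydro-3aH-indene-3a-carboxylate | C1C[C@@]2(C(=O)OC)CC[C@H](C(C)=C)[C@@H]2CC13OCCO3
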